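(The numbers in the tables were computed for an exercise; the scatter is artificial.)

A small charge of enzyme has a long way to go: in noon, dusk and winter, 10 µM of free enzyme faces 0.10 M of solid substrate, so each enzyme charged must turn over 10000 times on average to turn that solid substrate into target.

| flask | solid substrate | second substrate | free enzyme | added ligand | temperature | remark | time |
|---|---|---|---|---|---|---|---|
| south | 0.10 M | 0.050 M | 6.7 µM | 59 µM | −25 °C | run made earlier |  |
| east | 0.10 M | 0.050 M | 15 µM | 59 µM | 10 °C | run made earlier |  |
| south-east | 0.10 M | 0.050 M | 10 µM | 30 µM | −25 °C | run made earlier |  |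
| noon | 0.10 M | 0.0500 M | 10 µM | 59 µM | 10 °C |  | 10 h |
| dusk | 0.10 M | 0.0500 M | 10 µM | 59 µM | −20 °C |  | 10 h |
| winter | 0.10 M | 0.0500 M | 10 µM | 59 µM | 40 °C |  | 10 h |

| run | time / h | target / % | solid substrate / % |
|---|---|---|---|
| south | 5.00 | 0 | 14.1 |
| south | 8.00 | 1.4 | 13.2 |
| south | 12.0 | 0.5 | 12.6 |
| south | 15.0 | 0.8 | 12.0 |
| south | 25.0 | 2.1 | 11.7 |
| south | 30.0 | 2.4 | 10.0 |
| south | 60.0 | 4.2 | 9.0 |
| east | 0.833 | 2.5 | 53.3 |
| east | 1.33 | 7.3 | 36.9 |
| east | 2.00 | 10.9 | 20.9 |
| east | 3.00 | 15.5 | 8.8 |
| east | 4.00 | 23.4 | 0.4 |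
| east | 6.00 | 34.0 | 0 |
| east | 10.0 | 53.4 | 0.2 |
| south-east | 5.00 | 1.0 | 14.7 |
| south-east | 15.0 | 1.4 | 11.8 |
| south-east | 30.0 | 3.1 | 9.7 |
| south-east | 50.0 | 5.4 | 6.8 |
| south-east | 60.0 | 6.9 | 5.9 |

(scatter of a reading: 0.5 percentage points)

* the flask that comes out highest in amount of target, in percent of the solid substrate charged, or "all alike" when all lie within 1.5 percentage points (noon / dusk / winter / all alike)
* target at the end, in percent of the solid substrate charged, noon
* target at the end, in percent of the solid substrate charged, dusk
* target at the end, in percent of the solid substrate charged, winter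

- at the start none of the solid substrate is in solution
- what has only dissolved of solid substrate counts as not reacted
- a reading or a percentage of target counts all its forms, free or not

First ask which comes first, dissolving or reaction. By 0.833 h the east run has lost 46.7% of its solid but shows 2.5% of target, so dissolving runs far ahead, and you can treat the reaction as the rate-limiting step there.

Next ask whether that reaction slows. The readings of the east run give 356 h⁻¹ up to 10.0 h for the average turnover frequency, target made per free enzyme charged per hour since the start. Up to 6.00 h they give 378 h⁻¹, so in the east run target climbs almost steadily, in zero order, with the solid reading at 0%. The last target reading of the east run, 0.0534 M, also exceeds the 0.050 M of second substrate charged, so that charge did not cap target there.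

Then ask what temperature does. At −25 °C the south-east run gives 11.5 h⁻¹, and the south run, with twice the ligand and less enzyme, gives 10.4 h⁻¹, close enough that I carry one cold figure forward. Spreading the logarithm evenly over the degrees between the east and south-east runs, I reckon 35.6% for noon and 1.88% for dusk. Stretched far beyond the runs, the same line gives an estimate for winter of 6750 h⁻¹, which would need 1.48 h; even with the 4.00 h added that the east run's solid took to read 0.4%, this stays inside 10 h, so I expect winter near the whole charge and highest.

The forecast gives 36% for noon, 2% for dusk and 90% for winter, with winter highest, noting “Enzyme denaturation at 40 °C is untested”; its winter figure stands below mine.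

The flasks give 37.4% in noon, 2.15% in dusk and 98.0% in winter, so winter comes highest.

    free enzyme → unfolded enzyme (k = 4.40 × 10⁻⁴ min⁻¹, Ea = 279 kJ mol⁻¹)
    starting material + free enzyme ⇌ complex A (K = 14.0 L mol⁻¹, k = 23000 L mol⁻¹ min⁻¹, Ea = 43.0 kJ mol⁻¹, ΔH = −55.0 kJ mol⁻¹)
    complex A → free enzyme + target (k = 140 min⁻¹, Ea = 65.0 kJ mol⁻¹)
    complex B → free enzyme + second product (k = 180 min⁻¹, Ea = 81.0 kJ mol⁻¹)
    free enzyme + added ligand ⇌ idle complex (K = 18000 L mol⁻¹, k = 750 L mol⁻¹ min⁻¹, Ea = 35.0 kJ mol⁻¹, ΔH = −28.0 kJ mol⁻¹)
    solid substrate ⇌ starting material, rate k6*(cs6 - [starting material]) while solid is left; crystals form when [starting material] > cs6 (solubility = 0.0870 M, k = 0.0150 min⁻¹)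
    crystals ⇌ target, rate k7*(cs7 - [target]) while solid is left; crystals form when [target] > cs7 (solubility = 0.0650 M, k = 0.0450 min⁻¹)
    second substrate + free enzyme ⇌ complex B (K = 12.0 L mol⁻¹, k = 85000 L mol⁻¹ min⁻¹, Ea = 38.0 kJ mol⁻¹, ΔH = −2.00 kJ mol⁻¹)
    (constants at 40 °C)

In noon at 10.0 h, complex A, the resting state of the round, holds 58.9% of the catalyst. Noon's average turnover frequency up to 10 h comes to 374 h⁻¹, beside the 356 h⁻¹ read from the east run. For the neighbour, dusk's recipe at 5 °C, the same reckoning gives 218 h⁻¹ and so 21.8% of target; the computed flask gives 26.0%.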